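**Retrosynthetic overview**

1. Target (6,7-seco-ent-kaurane 7,20-spirolactone, ent-kaurane numbering): the C1 enone and C6 aldehyde are unveiled last from a 1,6-bis-silyl ether; 15-OAc and the 16-methylene come from a 15-ketone.
2. Feature used: ring D is the cyclopentane C8–C15–C16–C13–C14, oxygenated at C15 next to quaternary C8 and bridging C8 and C13 of ring C. It is opened at C13–C16 via a C12–C13–C16 cyclopropyl ketone, made by adding the carbenoid of a C8 diazomethyl ketone (C16) across a ring-C C12=C13 bond; samarium diiodide then cleaves C12–C16.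
3. Ring C (C8, C9, C11–C14): Diels–Alder reaction of butadiene with the C8=C9 bond of a 2-(allyloxycarbonyl) unsaturated spiro-δ-lactone; the ester carbon becomes C15.
4. Lactone ring: Knoevenagel condensation of a C9 aldehyde with diallyl malonate, then lactonisation of C20–OH; quaternary C10 by two successive enolate one-carbon homologations (C20, then C9).
5. Ring A: asymmetric 1,4-vinylation of 4,4-dimethylcyclohexa-2,5-dienone (sets C5, brings C6). Ring order: A, lactone, C, D.

Key step: step 17

Abbreviations and numbering: TBS = tert-butyldimethylsilyl; PMB = 4-methoxybenzyl. ent-Kaurane locants are used in the text: ring A = C1–C5, C10; C6 = arm on C5; C20 and C9 = arms on C10; C7 = lactone C=O; ring C = C8, C9, C11–C14; ring D = C8, C15, C16, C13, C14; C17 = exocyclic CH2. In the monocyclic compounds the IUPAC ring locants 1–5 are C1–C5 and locant 6 is C10.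

Remark 1: the sense of induction of (R)-BINAP in step 2 is taken from that known for 2-cyclohexenone; should the gem-dimethyl group reverse it, (S)-BINAP is used.
Remark 2: a free ring-A enone would be reduced by samarium diiodide (step 18) and would compete in the C15 Luche reduction (step 20), so ring A is carried from step 14 to step 22 as its 1-silyloxy-2-ene.
Remark 3: the temporary C1 carbinol centre from step 13 is drawn with oxygen cis to C20; it is erased in step 23, so either epimer serves.

**Route**

Step 1
Reactants: 1 4,4-dimethylcyclohex-2-en-1-one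
Product: 2 4,4-dimethylcyclohexa-2,5-dien-1-one
Conditions: DDQ, TsOH (cat.), dioxane, reflux
Reagents that add atoms: none
Why: DDQ dehydrogenation through the enol can only desaturate the C1-side CH2–CH2 bond because C4 is quaternary, which gives the cross-conjugated, prochiral dienone.

Step 2
Reactants: 2 4,4-dimethylcyclohexa-2,5-dien-1-one; 3 potassium vinyltrifluoroborate
Product: 4 (R)-4,4-dimethyl-5-vinylcyclohex-2-en-1-one
Conditions: [Rh(cod)2]BF4 (3 mol%), (R)-BINAP (3.3 mol%), 3 (1.05 equiv), toluene/H2O, 100 °C
Reagents that add atoms: potassium vinyltrifluoroborate (3), C=C[B-](F)(F)F.[K+]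
Why: Hayashi–Miyaura asymmetric 1,4-addition, in which the BINAP-bound vinylrhodium species (monovalent rhodium) adds to one enantiotopic enone arm and the ligand selects the face, so that the single new centre C5 should form as the R isomer while the second enone survives because only one equivalent of boron reagent is used.

Step 3
Reactants: 4 (R)-4,4-dimethyl-5-vinylcyclohex-2-en-1-one
Product: 6 (S)-5-(hydroxymethyl)-4,4-dimethylcyclohex-2-en-1-one, via C6 aldehyde 5 (not isolated)
Conditions: O3, CH2Cl2/MeOH, −78 °C (Sudan Red 7B endpoint); PPh3, −78 → 0 °C; NaBH4 (0.5 equiv), −78 °C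
Reagents that add atoms: ozone, [O-][O+]=O
Why: Chemoselective ozonolysis cleaves the electron-rich terminal vinyl group in preference to the conjugated enone, and NaBH4 at −78 °C reduces the aldehyde far faster than the enone carbonyl, the cold one-pot sequence leaving no time for the aldehyde α-centre C5 to enolise.

Step 4
Reactants: 6 (S)-5-(hydroxymethyl)-4,4-dimethylcyclohex-2-en-1-one
Product: 7 (S)-5-(TBS-oxymethyl)-4,4-dimethylcyclohex-2-en-1-one
Conditions: TBSCl, imidazole, DMF, 0 °C → rt
Reagents that add atoms: tert-butyldimethylsilyl chloride (TBSCl), CC(C)(C)[Si](C)(C)Cl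
Why: Standard silylation of the primary alcohol gives an ether that should survive the amide bases, oxidants and Lewis acids used before step 22.

Step 5
Reactants: 8 4-methoxybenzyl alcohol; 9 chloromethyl methyl sulfide
Product: 10 1-methoxy-4-{[(methylsulfanyl)methoxy]methyl}benzene
Conditions: NaH, NaI (cat.), DME, 0 °C → rt
Reagents that add atoms: chloromethyl methyl sulfide (9), CSCCl
Why: Williamson etherification of the sodium alkoxide with the activated α-chloro sulfide gives the methylthiomethyl ether.

Step 6
Reactants: 10 1-methoxy-4-{[(methylsulfanyl)methoxy]methyl}benzene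
Product: 11 1-[(chloromethoxy)methyl]-4-methoxybenzene (PMB chloromethyl ether)
Conditions: SO2Cl2, CH2Cl2, −78 °C; used crude
Reagents that add atoms: sulfuryl chloride, O=S(=O)(Cl)Cl
Why: Chlorinolysis of the O,S-acetal through a chlorosulfonium ion releases methanesulfenyl chloride and leaves the chloromethyl ether, a hydroxymethyl cation equivalent whose PMB group can later be removed oxidatively.

Step 7
Reactants: 7 (S)-5-(TBS-oxymethyl)-4,4-dimethylcyclohex-2-en-1-one; 11 PMB chloromethyl ether
Product: 12 trans-6-(PMB-oxymethyl)-5-(TBS-oxymethyl)-4,4-dimethylcyclohex-2-en-1-one (C5 as in 7; major C10 epimer)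
Conditions: LiN(iPr)2, THF, −78 °C; then 11, −78 → −40 °C
Reagents that add atoms: PMB chloromethyl ether (11), COc1ccc(COCCl)cc1
Why: Enolate alkylation, in which C10 is the only enolisable position (C4 is quaternary, so there is no γ-hydrogen) and the kinetic lithium enolate is alkylated by the reactive α-chloro ether trans to the C5 arm, at a centre that is re-formed in step 8 so that its epimer ratio is of no consequence.

Step 8
Reactants: 12 trans-6-(PMB-oxymethyl)-5-(TBS-oxymethyl)-4,4-dimethylcyclohex-2-en-1-one; 13 formaldehyde (monomeric gas from cracked paraformaldehyde)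
Product: 14 6-(hydroxymethyl)-6-(PMB-oxymethyl)-5-(TBS-oxymethyl)-4,4-dimethylcyclohex-2-en-1-one (hydroxymethyl C9 trans and PMB-oxymethyl C20 cis to the C5 arm)
Conditions: LiN(iPr)2, THF, −78 °C; CH2O (gas), −78 °C; AcOH quench at −78 °C
Reagents that add atoms: formaldehyde (13), C=O
Why: Aldol addition of the tetrasubstituted lithium enolate to formaldehyde creates the quaternary C10, because the C5 silyloxymethyl group sits pseudoaxial to avoid allylic strain with the C10 substituent and formaldehyde adds to the opposite face, placing C9 trans and C20 cis to C6, while the cold acidic quench forestalls retro-aldol cleavage.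

Step 9
Reactants: 14 6-(hydroxymethyl)-6-(PMB-oxymethyl) ketone
Product: 15 1-(PMB-oxymethyl)-6-(TBS-oxymethyl)-5,5-dimethyl-2-oxocyclohex-3-ene-1-carbaldehyde (formyl C9 trans to the C5 arm)
Conditions: Dess–Martin periodinane, CH2Cl2, 0 °C → rt
Reagents that add atoms: none
Why: Dess–Martin oxidation of the neopentyl primary alcohol under non-basic conditions gives the non-enolisable β-keto aldehyde without deformylation.

Step 10
Reactants: 15 C9 keto aldehyde; 16 diallyl malonate
Product: 17 diallyl 2-(cyclohexenylmethylidene)malonate (C9=C8 alkylidene malonate; C10 and C5 as in 15)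
Conditions: TiCl4, pyridine, THF, 0 °C → rt
Reagents that add atoms: diallyl malonate (16), C=CCOC(=O)CC(=O)OCC=C
Why: Knoevenagel condensation under Lehnert conditions (TiCl4 tempered by THF and pyridine) is the variant suited to hindered neopentyl aldehydes and avoids the nucleophilic amines that would deformylate the β-keto aldehyde, the allyl esters being chosen because one must later be cleaved under neutral conditions.

Step 11
Reactants: 17 alkylidene malonate
Product: 19 allyl 11-(TBS-oxymethyl)-10,10-dimethyl-3,7-dioxo-2-oxaspiro[5.5]undeca-4,8-diene-4-carboxylate (lactone CH2O C20 cis to the C5 arm), via hydroxy diester 18 (not isolated)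
Conditions: DDQ, CH2Cl2/pH 7 buffer, 0 °C → rt; then CSA (cat.), CH2Cl2, rt
Reagents that add atoms: none
Why: Oxidative cleavage of the PMB ether by DDQ frees the C20 alcohol, which closes the six-membered lactone on the ester cis to C10 (transesterification with loss of allyl alcohol), while the C6 silyl ether stays in place so that no oxa-Michael addition to C9 can occur.

Step 12
Reactants: 19 spirolactone dienophile; 20 buta-1,3-diene
Product: 21 Diels–Alder adduct: allyl C8-carboxylate of the cis-fused cyclohexene spirolactone (ring A 1-oxo-2-ene, ring C 12-ene, H9 cis to the C8 ester, ring C on the lactone face syn to C1)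
Conditions: 20 (excess), ZnCl2, CH2Cl2, 0 °C → rt, sealed tube
Reagents that add atoms: buta-1,3-diene (20), C=CC=C
Why: Normal-demand Diels–Alder reaction of the doubly activated C8=C9 bond (ZnCl2 chelated by the lactone and ester carbonyls), in which suprafacial addition fixes the cis lactone/ring-C fusion and the diene should add to the face flanked by the flat C1 carbonyl, anti to the C5 arm with its silyloxymethyl group and gem-dimethyl neighbour, which sets C8 and C9 relative to C10.

Step 13
Reactants: 21 Diels–Alder adduct
Product: 22 1-hydroxy adduct (ring A 1-ol-2-ene, hydroxyl cis to C20)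
Conditions: NaBH4, CeCl3·7H2O, MeOH, −78 → −40 °C
Reagents that add atoms: none
Why: Luche 1,2-reduction touches only the C1 enone carbonyl at this temperature and masks ring A as an allylic alcohol, hydride being expected anti to the pseudoaxial C20 arm at a centre that is removed again in step 23.

Step 14
Reactants: 22 1-hydroxy adduct
Product: 23 1,6-bis-TBS ether allyl ester
Conditions: TBSOTf, 2,6-lutidine, CH2Cl2, −78 → 0 °C
Reagents that add atoms: tert-butyldimethylsilyl triflate (TBSOTf), CC(C)(C)[Si](C)(C)OS(=O)(=O)C(F)(F)F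
Why: Silylation of the hindered secondary alcohol with the silyl triflate and a non-nucleophilic base forestalls acyl transfer from the lactone to the C1 oxygen and gives a second ether that later comes off together with the C6 ether.

Step 15
Reactants: 23 1,6-bis-TBS ether allyl ester
Product: 24 C8 carboxylic acid
Conditions: Pd(PPh3)4 (5 mol%), morpholine, THF, 0 °C → rt; cold pH 4 work-up
Reagents that add atoms: none
Why: Tsuji–Trost deallylation (zerovalent palladium forms a π-allyl complex that morpholine captures) frees the C8 acid under neutral conditions without touching the lactone, the silyl ethers or the ring-C alkene and without the heat that would decarboxylate this malonic half-acid.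

Step 16
Reactants: 24 C8 carboxylic acid; 25 (trimethylsilyl)diazomethane
Product: 27 C8 diazomethyl ketone (15-oxo-16-diazo; ring C 12-ene), via acid chloride 26 (not isolated)
Conditions: 1-chloro-N,N,2-trimethylprop-1-en-1-amine (Ghosez reagent), CH2Cl2, 0 °C → rt; then 25 (3 equiv), MeCN/THF, 0 °C → rt
Reagents that add atoms: (trimethylsilyl)diazomethane (25), C[Si](C)(C)C=[N+]=[N-]
Why: Arndt–Eistert-type acylation, in which the acid chloride is made under neutral conditions that spare the silyl ethers, cannot form a ketene because C8 is quaternary, and acylates the diazo carbon, chloride then removing the silyl group to leave the diazomethyl ketone whose carbon is C16.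

Step 17
Reactants: 27 C8 diazomethyl ketone
Product: 28 15-oxo-12,16-cyclo ketone (cyclopropane C12–C13–C16 on the ring-C face syn to C15)
Conditions: Rh2(OAc)4 (1 mol%), CH2Cl2, rt, slow addition of 27
Reagents that add atoms: none
Why: Rh2(OAc)4 (divalent rhodium) expels N2 from the diazoketone to give an electrophilic carbenoid at C16, which adds in a concerted, asynchronous [2+1] fashion to the C12=C13 bond, forming C13–C16 and C12–C16. The closest known reaction is the copper- or rhodium-catalysed cyclisation of cyclohex-3-enyl diazomethyl ketones to tricyclo[3.2.1.0^2,7]octan-6-ones. The cyclopentanone ring (C8, C15, C16, C13, C14) closes by bonding C16 to the proximal alkene carbon C13 in a five-membered exo mode, and the cyclopropane (C12, C13, C16) closes in the same event by a three-membered exo closure of C16 onto C12. C13, C12 and C16 are all controlled by the quaternary C8, because the two-atom tether can deliver C16 only to the alkene face syn to the acyl arm when that arm is axial on ring C, so no other diastereomer is geometrically possible. The step needs cyclopropanation to outrun insertion into the axial allylic C11–H bond and capture of the carbenoid by the lactone carbonyl oxygen, and the cis alkene held at bonding distance under the axial arm, the low nucleophilicity of a lactone carbonyl and the low stationary concentration of diazoketone should secure this.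

Step 18
Reactants: 28 15-oxo-12,16-cyclo ketone
Product: 29 17-nor-15-ketone (bicyclo[3.2.1]octan-15-one, C12 and C16 now CH2)
Conditions: SmI2 (2.5 equiv), THF/MeOH, −78 °C
Reagents that add atoms: none
Why: Reductive cleavage of a cyclopropyl ketone by two single-electron transfers from samarium diiodide, in which the ketyl opens the C12–C16 bond because it lies out of the cyclopentanone plane and overlaps the carbonyl π system whereas C13–C16 lies in that plane, methanol then protonating C12 and the samarium enolate while the lactone, silyl ethers and isolated alkene are inert.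

Step 19
Reactants: 29 17-nor-15-ketone; 30 N,N-dimethylmethylideneammonium iodide (Eschenmoser's salt)
Product: 33 16-methylene-15-ketone, via Mannich base 31 (not isolated), via ammonium iodide 32 (not isolated)
Conditions: LiN(SiMe3)2, THF, −78 °C; 30, −78 °C → rt; MeI, CH2Cl2, rt; DBU, rt
Reagents that add atoms: Eschenmoser's salt (30), C=[N+](C)C.[I-]
Why: Eschenmoser methylenation, in which C16 is the only enolisable position of the 15-ketone (C8 is quaternary), its lithium enolate undergoes a Mannich reaction with the iminium salt, and quaternisation followed by base-induced loss of trimethylamine gives the exocyclic enone.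

Step 20
Reactants: 33 16-methylene-15-ketone
Product: 34 15-alcohol (hydroxyl syn to the C9–C11–C12 bridge)
Conditions: NaBH4, CeCl3·7H2O, MeOH, −78 → 0 °C
Reagents that add atoms: none
Why: Luche 1,2-reduction of the only carbonyl still reducible, with hydride delivered to the exo face of ring D (the face away from the C9–C11–C12 bridge, whose axial C11 hydrogen shields the other face), which should place the C15 oxygen syn to that bridge as in the target.

Step 21
Reactants: 34 15-alcohol; 35 acetic anhydride
Product: 36 15-acetate 1,6-bis-TBS ether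
Conditions: 35, pyridine, DMAP (cat.), CH2Cl2, rt
Reagents that add atoms: acetic anhydride (35), CC(=O)OC(C)=O
Why: DMAP-catalysed acetylation of the hindered secondary allylic alcohol proceeds at oxygen with retention at C15.

Step 22
Reactants: 36 15-acetate 1,6-bis-TBS ether
Product: 37 15-acetate 1,6-diol
Conditions: HF·pyridine, THF/pyridine, 0 °C → rt
Reagents that add atoms: none
Why: Fluoride-mediated desilylation with buffered HF·pyridine removes both silyl ethers while leaving the acetate, the lactone and the exocyclic alkene, which a basic fluoride source might disturb.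

Step 23
Reactants: 37 15-acetate 1,6-diol
Product: 38 CNP0108627.4 (15-acetoxy-1,6-dioxo-6,7-seco-ent-kaura-2,16-dien-7,20-olide)
Conditions: (COCl)2, DMSO, CH2Cl2, −78 °C; Et3N, −78 → 0 °C
Reagents that add atoms: none
Why: Swern oxidation converts both alcohols into alkoxysulfonium salts before base is added, so the allylic C1 alcohol gives the enone and the primary C6 alcohol gives the aldehyde without an intermediate lactol that could be over-oxidised to a lactone, and the brief cold exposure to amine should not epimerise C5, which is flanked by two quaternary carbons.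

**Compound list**

1 | 4,4-dimethylcyclohex-2-en-1-one | CC1(C)CCC(=O)C=C1 | starting material
2 | 4,4-dimethylcyclohexa-2,5-dien-1-one | CC1(C)C=CC(=O)C=C1 | intermediate
3 | potassium vinyltrifluoroborate | C=C[B-](F)(F)F.[K+] | starting material
4 | (R)-4,4-dimethyl-5-vinylcyclohex-2-en-1-one | O=C1C=CC(C)(C)[C@@H](C=C)C1 | intermediate
5 | (S)-2,2-dimethyl-5-oxocyclohex-3-ene-1-carbaldehyde (C6 aldehyde) | O=C1C=CC(C)(C)[C@@H](C=O)C1 | intermediate (not isolated)
6 | (S)-5-(hydroxymethyl)-4,4-dimethylcyclohex-2-en-1-one | O=C1C=CC(C)(C)[C@@H](CO)C1 | intermediate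
7 | (S)-5-(TBS-oxymethyl)-4,4-dimethylcyclohex-2-en-1-one | O=C1C=CC(C)(C)[C@@H](CO[Si](C)(C)C(C)(C)C)C1 | intermediate
8 | 4-methoxybenzyl alcohol | COc1ccc(CO)cc1 | starting material
9 | chloromethyl methyl sulfide | CSCCl | starting material
10 | 1-methoxy-4-{[(methylsulfanyl)methoxy]methyl}benzene | COc1ccc(COCSC)cc1 | intermediate
11 | 1-[(chloromethoxy)methyl]-4-methoxybenzene (PMB chloromethyl ether) | COc1ccc(COCCl)cc1 | intermediate
12 | trans-6-(PMB-oxymethyl)-5-(TBS-oxymethyl)-4,4-dimethylcyclohex-2-en-1-one | O=C1C=CC(C)(C)[C@@H](CO[Si](C)(C)C(C)(C)C)[C@@H]1COCc2ccc(OC)cc2 | intermediate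
13 | formaldehyde | C=O | starting material
14 | 6-(hydroxymethyl)-6-(PMB-oxymethyl)-5-(TBS-oxymethyl)-4,4-dimethylcyclohex-2-en-1-one (C9 trans, C20 cis to the C5 arm) | OC[C@]1(COCc2ccc(OC)cc2)C(=O)C=CC(C)(C)[C@H]1CO[Si](C)(C)C(C)(C)C | intermediate
15 | 1-(PMB-oxymethyl)-6-(TBS-oxymethyl)-5,5-dimethyl-2-oxocyclohex-3-ene-1-carbaldehyde | O=C[C@]1(COCc2ccc(OC)cc2)C(=O)C=CC(C)(C)[C@H]1CO[Si](C)(C)C(C)(C)C | intermediate
16 | diallyl malonate | C=CCOC(=O)CC(=O)OCC=C | starting material
17 | diallyl 2-(cyclohexenylmethylidene)malonate (C9=C8; C20–OPMB) | C=CCOC(=O)C(C(=O)OCC=C)=C[C@]1(COCc2ccc(OC)cc2)C(=O)C=CC(C)(C)[C@H]1CO[Si](C)(C)C(C)(C)C | intermediate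
18 | hydroxy diester (C20–OH) | C=CCOC(=O)C(C(=O)OCC=C)=C[C@]1(CO)C(=O)C=CC(C)(C)[C@H]1CO[Si](C)(C)C(C)(C)C | intermediate (not isolated)
19 | allyl 11-(TBS-oxymethyl)-10,10-dimethyl-3,7-dioxo-2-oxaspiro[5.5]undeca-4,8-diene-4-carboxylate | C=CCOC(=O)C1=C[C@]2(COC1=O)C(=O)C=CC(C)(C)[C@H]2CO[Si](C)(C)C(C)(C)C | intermediate
20 | buta-1,3-diene | C=CC=C | starting material
21 | Diels–Alder adduct, allyl C8-carboxylate (1-oxo-2-ene, 12-ene, 6-OTBS, 7,20-lactone) | C1=CC[C@@H]3[C@](C1)(C(=O)OC[C@]32C(=O)C=CC(C)(C)[C@H]2CO[Si](C)(C)C(C)(C)C)C(=O)OCC=C | intermediate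
22 | 1-hydroxy adduct (hydroxyl cis to C20) | C1=CC[C@@H]3[C@](C1)(C(=O)OC[C@]32[C@@H](O)C=CC(C)(C)[C@H]2CO[Si](C)(C)C(C)(C)C)C(=O)OCC=C | intermediate
23 | 1,6-bis-TBS ether allyl ester | C1=CC[C@@H]3[C@](C1)(C(=O)OC[C@]32[C@@H](O[Si](C)(C)C(C)(C)C)C=CC(C)(C)[C@H]2CO[Si](C)(C)C(C)(C)C)C(=O)OCC=C | intermediate
24 | C8 carboxylic acid | C1=CC[C@@H]3[C@](C1)(C(=O)OC[C@]32[C@@H](O[Si](C)(C)C(C)(C)C)C=CC(C)(C)[C@H]2CO[Si](C)(C)C(C)(C)C)C(=O)O | intermediate
25 | (trimethylsilyl)diazomethane | C[Si](C)(C)C=[N+]=[N-] | starting material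
26 | C8 acid chloride | C1=CC[C@@H]3[C@](C1)(C(=O)OC[C@]32[C@@H](O[Si](C)(C)C(C)(C)C)C=CC(C)(C)[C@H]2CO[Si](C)(C)C(C)(C)C)C(=O)Cl | intermediate (not isolated)
27 | C8 diazomethyl ketone (key-step precursor) | C1=CC[C@@H]3[C@](C1)(C(=O)OC[C@]32[C@@H](O[Si](C)(C)C(C)(C)C)C=CC(C)(C)[C@H]2CO[Si](C)(C)C(C)(C)C)C(=O)C=[N+]=[N-] | intermediate
28 | 15-oxo-12,16-cyclo ketone (key-step product) | [C@@H]16[C@@H]2[C@H]6C[C@@H]3[C@](C2)(C(=O)OC[C@]32[C@@H](O[Si](C)(C)C(C)(C)C)C=CC(C)(C)[C@H]2CO[Si](C)(C)C(C)(C)C)C1=O | intermediate
29 | 17-nor-15-ketone (bicyclo[3.2.1]octan-15-one) | C1[C@@H]2CC[C@@H]3[C@](C2)(C(=O)OC[C@]32[C@@H](O[Si](C)(C)C(C)(C)C)C=CC(C)(C)[C@H]2CO[Si](C)(C)C(C)(C)C)C1=O | intermediate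
30 | N,N-dimethylmethylideneammonium iodide (Eschenmoser's salt) | C=[N+](C)C.[I-] | starting material
31 | Mannich base (16-exo-CH2NMe2) | CN(C)C[C@H]1[C@@H]2CC[C@@H]3[C@](C2)(C(=O)OC[C@]32[C@@H](O[Si](C)(C)C(C)(C)C)C=CC(C)(C)[C@H]2CO[Si](C)(C)C(C)(C)C)C1=O | intermediate (not isolated)
32 | trimethylammonium iodide of 31 | C[N+](C)(C)C[C@H]1[C@@H]2CC[C@@H]3[C@](C2)(C(=O)OC[C@]32[C@@H](O[Si](C)(C)C(C)(C)C)C=CC(C)(C)[C@H]2CO[Si](C)(C)C(C)(C)C)C1=O.[I-] | intermediate (not isolated)
33 | 16-methylene-15-ketone | C=C1[C@@H]2CC[C@@H]3[C@](C2)(C(=O)OC[C@]32[C@@H](O[Si](C)(C)C(C)(C)C)C=CC(C)(C)[C@H]2CO[Si](C)(C)C(C)(C)C)C1=O | intermediate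
34 | 15-alcohol | C=C1[C@@H]2CC[C@@H]3[C@](C2)(C(=O)OC[C@]32[C@@H](O[Si](C)(C)C(C)(C)C)C=CC(C)(C)[C@H]2CO[Si](C)(C)C(C)(C)C)[C@@H]1O | intermediate
35 | acetic anhydride | CC(=O)OC(C)=O | starting material
36 | 15-acetate 1,6-bis-TBS ether | C=C1[C@@H]2CC[C@@H]3[C@](C2)(C(=O)OC[C@]32[C@@H](O[Si](C)(C)C(C)(C)C)C=CC(C)(C)[C@H]2CO[Si](C)(C)C(C)(C)C)[C@@H]1OC(C)=O | intermediate
37 | 15-acetate 1,6-diol | C=C1[C@@H]2CC[C@@H]3[C@](C2)(C(=O)OC[C@]32[C@@H](O)C=CC(C)(C)[C@H]2CO)[C@@H]1OC(C)=O | intermediate
38 | CNP0108627.4 | C=C1[C@@H]2CC[C@@H]3[C@](C2)(C(=O)OC[C@]32C(=O)C=CC(C)(C)[C@H]2C=O)[C@@H]1OC(C)=O | target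

**Step count and risks**

Total step count: 23 (steps 5 and 6 prepare reagent 11). Longest linear sequence: 21 steps (steps 1–4 and 7–23).

Steps most likely to fail:

1. Step 17. The carbenoid may insert into the axial allylic C11–H bond, or be captured by the lactone carbonyl oxygen as a five-membered carbonyl ylide, faster than it adds to C12=C13. The fallback avoids a carbene; it sets out from acid chloride 26 and returns at 29. Me2CuLi (THF, −78 °C) converts 26 into the C8 methyl ketone F1. TMSOTf/Et3N gives the trimethylsilyl enol ether F2, since only the methyl group can enolise. Pd(OAc)2 in MeCN then effects a cycloalkenylation of the silyl enol ether (Kende and Toyota–Ihara type): divalent palladium activates C12=C13, C16 attacks C13 in a five-membered exo closure, and β-hydride elimination toward C11 gives the bicyclo[3.2.1]oct-11-en-15-one F3. Diimide (2-nitrobenzenesulfonyl hydrazide, Et3N) should saturate the strained, unhindered C11=C12 bond in preference to the shielded C2=C3 bond and deliver 29.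

2. Step 12. The neopentyl-flanked trisubstituted dienophile may react too slowly with unactivated butadiene, so that diene polymerisation takes over and forcing temperatures erode the facial preference. The fallback sets out from 19 and returns at 24. 2-(Trimethylsilyloxy)buta-1,3-diene, an electron-rich diene, should add near room temperature (toluene, 40 °C) with para orientation, its CH2 terminus next to the silyloxy carbon bonding to the electrophilic C9. This gives the silyl enol ether adduct F4 with the C12=C13 bond already in place. CsF/PhNTf2 (DME) converts it regiospecifically into the C12 enol triflate F5. Luche reduction at C1 gives the 1-hydroxy enol triflate F6, and TBSOTf/2,6-lutidine gives the 1-O-TBS enol triflate F7, as in steps 13 and 14. Pd(OAc)2/PPh3 with HCO2H/Et3N (zerovalent palladium formed in the flask) then reduces the enol triflate to the C12–H alkene and cleaves the allyl ester in the same operation, giving acid 24.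

3. Step 8. The lithium enolate of 12 may lose the β-(PMB)oxy group by elimination, or the lithium aldolate may revert by retro-aldol cleavage, with loss of material and of facial selectivity. The fallback sets out from 12 and returns at 14. LiN(iPr)2 with TMSCl present (in situ quench, −78 °C) gives the neutral trimethylsilyl dienol ether F8. This is hydroxymethylated with aqueous formaldehyde and Sc(OTf)3 in THF (Mukaiyama-type aldol), non-basic conditions under which neither elimination nor retro-aldol cleavage should occur; the same face anti to the C5 arm is attacked.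

**Further compounds**

F1 | step 17 | C8 methyl ketone | C1=CC[C@@H]3[C@](C1)(C(=O)OC[C@]32[C@@H](O[Si](C)(C)C(C)(C)C)C=CC(C)(C)[C@H]2CO[Si](C)(C)C(C)(C)C)C(C)=O
F2 | step 17 | trimethylsilyl enol ether of F1 | C1=CC[C@@H]3[C@](C1)(C(=O)OC[C@]32[C@@H](O[Si](C)(C)C(C)(C)C)C=CC(C)(C)[C@H]2CO[Si](C)(C)C(C)(C)C)C(=C)O[Si](C)(C)C
F3 | step 17 | bicyclo[3.2.1]oct-11-en-15-one | C1[C@@H]2C=C[C@@H]3[C@](C2)(C(=O)OC[C@]32[C@@H](O[Si](C)(C)C(C)(C)C)C=CC(C)(C)[C@H]2CO[Si](C)(C)C(C)(C)C)C1=O
F4 | step 12 | C12 trimethylsilyl enol ether adduct | C1=C(O[Si](C)(C)C)C[C@@H]3[C@](C1)(C(=O)OC[C@]32C(=O)C=CC(C)(C)[C@H]2CO[Si](C)(C)C(C)(C)C)C(=O)OCC=C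
F5 | step 12 | C12 enol triflate | C1=C(OS(=O)(=O)C(F)(F)F)C[C@@H]3[C@](C1)(C(=O)OC[C@]32C(=O)C=CC(C)(C)[C@H]2CO[Si](C)(C)C(C)(C)C)C(=O)OCC=C
F6 | step 12 | 1-hydroxy enol triflate | C1=C(OS(=O)(=O)C(F)(F)F)C[C@@H]3[C@](C1)(C(=O)OC[C@]32[C@@H](O)C=CC(C)(C)[C@H]2CO[Si](C)(C)C(C)(C)C)C(=O)OCC=C
F7 | step 12 | 1-O-TBS enol triflate | C1=C(OS(=O)(=O)C(F)(F)F)C[C@@H]3[C@](C1)(C(=O)OC[C@]32[C@@H](O[Si](C)(C)C(C)(C)C)C=CC(C)(C)[C@H]2CO[Si](C)(C)C(C)(C)C)C(=O)OCC=C
F8 | step 8 | trimethylsilyl dienol ether of 12 | C[Si](C)(C)OC1=C(COCc2ccc(OC)cc2)[C@H](CO[Si](C)(C)C(C)(C)C)C(C)(C)C=C1
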